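## Structural features

The target is a 2,3-dihydro-1-benzofuran: benzene ring A (C3a to C7a) is fused to a five-membered ring that holds O1, C2 and C3. C2 carries a 4-hydroxy-3,5-dimethoxyphenyl (syringyl) ring and C3 a hydroxymethyl group (C9). These two adjacent stereocentres are trans, (2S,3R), and are the only ones in the molecule. Ring A is 1,2,3,5-tetrasubstituted: O1 on C7a, a methoxy group on C7, the C3 side chain on C3a, and an acetyl group on C5, para to C7a. The C2–O1 bond is a para-hydroxybenzyl aryl ether whose aryloxide is a good leaving group because of the para acetyl group, so strong acid or a free phenoxide can open it through a benzylic cation or quinone methide and scramble C2. The acetyl group is enolisable and the free phenol is easily oxidised. The real difficulty is to set the absolute configuration of the C2/C3 pair and then close the ether ring without touching either centre. The key step uses the fact that O1 is bonded to the aromatic carbon C7a, para to the acyl-bearing C5: a fluorine on C7a can be displaced by the C2 oxygen, so the new bond is made at an aryl carbon and not at a stereocentre.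

## Logic of the disconnections

**19 from 18 and 17.** Only two oxygen–protecting-group bonds are cut: O–Si on the syringyl phenol and O–CPh3 on C9. This leaves the skeleton, the ketone and both stereocentres untouched at the end. The forward steps must spare the C2–O1 benzylic aryl ether. Therefore the acid step (17 to 18) is run while the phenol is still silylated, and the buffered fluoride step (18 to 19) comes last.

**17 from 15.** The C–CH3 bond of the acetyl group is cut, taking the C5 substituent back to a methyl ester. A methyl ketone could not be present in the ring closure because the base would enolise it and the enolate would deactivate ring A. The ester has no acidic hydrogen and activates the para position. The forward step needs a single addition of a methyl nucleophile, which is secured by passing through amide 16 in the same flask.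

**15 from 14.** The O1–C7a bond is cut, opening the dihydrofuran ring to an acyclic fluoroarene alcohol. The cut is placed at the aryl carbon so that the C2–O bond is never broken. The configuration of 14 then maps onto 15 with retention, syn in the open chain becoming trans in the ring. The forward step needs ring A to accept an alkoxide at C7a (fluorine para to the ester) and needs only the C2 oxygen to be free.

**14 from 13 and 12.** The O–CPh3 bond at C9 is cut, then C9 is taken back to the acyl oxidation level and the N–acyl bond to the auxiliary is restored. Trityl is chosen for C9 because it goes selectively onto the primary hydroxyl and cannot shift to the neighbouring alkoxide, as a silyl or acyl group could. A free C9 alkoxide would close the isomeric five-membered ring. The forward reduction must remove the auxiliary without reducing the ring-A ester or reversing the aldol.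

**12 from 10 and 2.** The C2–C3 bond is cut. This is the only C–C bond between the two halves, and forming it by a syn-selective auxiliary aldol sets both stereocentres at once from two achiral-at-carbon fragments. The forward step needs the Z enolate and the facial bias of the (S)-benzyl auxiliary, which give the (2S,3S) adduct, the pattern required for (2S,3R)-19.

**10 from 7 and 8, 7 from 6, 6 from 4 and 5, 4 from 3.** The cuts are the imide N–C bond, the tert-butyl ester O–C bond, the bond from C3a to the future C3 methylene, and the C–B bond at C3a. This takes ring A back to a commercial benzoate that already carries the fluorine, the methoxy group and the acyl carbon in the right places. The C–H borylation must occur at the one position next to fluorine. The tert-butyl ester must be cleavable beside the methyl ester.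

**2 from 1.** The O–Si bond is cut. The phenol must be masked through the boron aldol, the hydride reduction, the amide base and the organomagnesium step. A hindered aryl silyl ether survives all of these and falls to fluoride at the end.

## Other disconnections considered

**Alternative 1:** The cut is at C2–C1' and C3–C3a, the two aryl–carbon bonds, with O1–C2 left for a later closure.
- **Forward key step:** the aryllithium from aryl bromide A4 adds to (E)-alkenyl boronate A3 to give an ate complex. Pd(OAc)2 with chiral MandyPhos activates ring-A aryl bromide A2. The arylpalladium species triggers a 1,2-shift of the syringyl group from boron to C2 while ring A is delivered to C3, anti across the former double bond. This gives boronic ester A1, (2R,3S) by its propoxy locants.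
- **In favour:** three simple fragments are joined in one catalytic enantioselective operation, with two C–C bonds and both stereocentres made at once and no auxiliary to attach or remove.
- **Against:** β-substituted alkenyl boronates are the less forgiving class for this coupling, because direct Suzuki transfer competes and the pinacol ligand may have to be replaced by a bulkier diol. A2 is hindered by its ortho alkoxy group. Ring A already carries its oxygen on C7a, so the ring must be closed by forming O1–C2. After oxidation of C–B to C–OH with retention, A1 has the relative configuration that would give trans only if the C2–O bond were kept. An invertive Mitsunobu closure would give the cis ring. Closure would therefore have to pass through the benzylic cation under acid, with trans reached by thermodynamic control, or a Z-alkenyl boronate would be needed.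
- **Comparison:** on convergence and longest linear sequence this alternative is the better plan, probably by two or three steps, and its stereocontrol is catalytic. On structure and mechanism the chosen plan is safer, because it never breaks the C2–O bond and its ring closure has no stereochemical question to answer.

**Alternative 2:** The cut is at C2–C3.
- **Forward key step:** aryldiazoacetate A6 loses N2 on Rh2(R-PTTL)4 (or its mirror image). The rhodium carbene inserts into the benzylic O–CH2 bond in a 1,5 fashion, closing the dihydrofuran ring, and NaOMe in the same pot epimerises C3 to give trans ester A5.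
- **In favour:** the ring and the C2–C3 bond are made together under catalytic asymmetric control. Both C–O bonds of O1 come from a simple phenol benzylation. The ester of A5 reduces directly to C9H2OH, and few protecting-group steps follow the key step.
- **Against:** the acetyl group must be masked as a dioxolane, since a free ketone would trap the carbene. A6 is a diazo compound and needs a ring-A ortho-hydroxyarylacetate that is itself several steps from commercial material. The C7 methoxy group sits next to the benzyloxy group and may change the conformation on which the enantioselectivity depends. The correct catalyst enantiomer must be found by trial. The final acid removal of the dioxolane and the methoxymethyl group meets the same labile C2–O1 bond as the chosen plan, here with the phenol free.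
- **Comparison:** on step economy and on avoiding a stoichiometric auxiliary this alternative is the equal or the better of the chosen plan. The trans relationship is secured in both plans in effect, so they are equal there. The chosen plan is ahead in predictability of the absolute configuration, which follows from a well-understood acyclic aldol and not from a catalyst on an untested substitution pattern.

**Alternative 3:** The cut is at C3–C9 and C2–C1', on a preformed benzofuran.
- **Forward key step:** benzofuran A8 is lithiated at C2 and combined with syringyl boronic ester A9 to give an ate complex. The allyl complex from allyl acetate, Pd2(dba)3 and BINAP (the enantiomer that gives the required 3S configuration) then alkylates C3 while the syringyl group shifts from boron to C2 on the opposite face. This dearomatises the furan ring and gives boronic ester A7, (2S,3S), with the aryl group trans to the allyl group.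
- **In favour:** O1–C2 and O1–C7a exist from the start, so there is no ring closure and no C–O stereochemical issue. Two C–C bonds and both centres arise in one catalytic step, and the route is modular in the aryl group.
- **Against:** the allyl group brings two carbons too many. Alkene isomerisation, ozonolysis and reduction are needed to reach C9H2OH, and they pass through an epimerisable C3 aldehyde beside electron-rich arenes. The tertiary α-oxy benzylic C–B bond must be protodeboronated with retention. A8 needs its own benzofuran synthesis.
- **Comparison:** on structure this alternative is the better plan for the ether ring, and it is equal in being stereochemically well defined at the key step. On mechanism it carries more open questions (protodeboronation, enantioselectivity with this benzofuran). On step economy it is behind the chosen plan, since four or five steps follow the key step besides the synthesis of A8.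

Key step: step 9

Remark: compounds 1, 3, 5 and 8 are taken as purchasable. The descriptor of the ring-A-bearing carbon changes from S in 12 to R in 13 only because the CIP ranking of its neighbours changes on reduction; the (S)-benzyl auxiliary was checked to lead to (2S,3R)-19.

## Route

Step 1
Reactants: 1 syringaldehyde (4-hydroxy-3,5-dimethoxybenzaldehyde)
Product: 2 3,5-dimethoxy-4-(triisopropylsilyloxy)benzaldehyde
Conditions: TIPSCl, imidazole, DMAP (cat.), DMF, 40 °C
Reagents that add atoms: triisopropylsilyl chloride, CC(C)[Si](Cl)(C(C)C)C(C)C
Why: O-silylation of a phenol made more acidic by the para formyl group; gentle warming should overcome the two flanking methoxy groups. The hindered aryl silyl ether is chosen to survive the boron triflate, borohydride, amide base and organomagnesium steps.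

Step 2
Reactants: 3 methyl 4-fluoro-3-methoxybenzoate
Product: 4 methyl 4-fluoro-3-methoxy-5-(4,4,5,5-tetramethyl-1,3,2-dioxaborolan-2-yl)benzoate
Conditions: [Ir(OMe)(cod)]2 (1.5 mol %), 4,4'-di-tert-butyl-2,2'-bipyridine (3 mol %), B2pin2 (1.0 equiv), THF, 80 °C (sealed)
Reagents that add atoms: bis(pinacolato)diboron, CC1(C)OB(OC1(C)C)B1OC(C)(C)C(C)(C)O1
Why: Iridium-catalysed aromatic C–H borylation under steric control: C2 lies between the ester and the methoxy group and C6 is ortho to the ester, so only C5, next to the small fluorine and bearing the most acidic C–H, should react.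

Step 3
Reactants: 4 methyl 4-fluoro-3-methoxy-5-(4,4,5,5-tetramethyl-1,3,2-dioxaborolan-2-yl)benzoate, 5 tert-butyl bromoacetate
Product: 6 methyl 3-(2-tert-butoxy-2-oxoethyl)-4-fluoro-5-methoxybenzoate
Conditions: Pd(OAc)2 (3 mol %), P(o-tol)3 (9 mol %), K3PO4, THF/H2O, 50 °C
Reagents that add atoms: none
Why: Suzuki–Miyaura coupling of an arylboronic ester with an α-bromo ester: oxidative addition of the C–Br bond to zerovalent palladium, transmetalation and reductive elimination, with no β-hydrogen to eliminate. The tert-butyl ester keeps the new carboxyl distinct from the ring methyl ester.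

Step 4
Reactants: 6 methyl 3-(2-tert-butoxy-2-oxoethyl)-4-fluoro-5-methoxybenzoate
Product: 7 2-[2-fluoro-3-methoxy-5-(methoxycarbonyl)phenyl]acetic acid
Conditions: CF3CO2H/CH2Cl2 (1:3), rt
Reagents that add atoms: none
Why: Acidolysis of a tert-butyl ester through the tert-butyl cation, which leaves as isobutene; the methyl ester and the aryl ethers are inert to these conditions.

Step 5
Reactants: 7 2-[2-fluoro-3-methoxy-5-(methoxycarbonyl)phenyl]acetic acid, 8 (S)-4-benzyl-2-oxazolidinone
Product: 10 methyl 3-{2-[(4S)-4-benzyl-2-oxo-1,3-oxazolidin-3-yl]-2-oxoethyl}-4-fluoro-5-methoxybenzoate, via mixed pivalic anhydride 9 (not isolated)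
Conditions: t-BuCOCl, Et3N, THF, −20 °C; then LiCl, 8, −20 °C to rt
Reagents that add atoms: none
Why: N-acylation of the oxazolidinone by a mixed anhydride, which is attacked at its less hindered acyl carbon. LiCl with Et3N activates the auxiliary without butyllithium, so the ring methyl ester is not at risk.

Step 6
Reactants: 10 methyl 3-{2-[(4S)-4-benzyl-2-oxo-1,3-oxazolidin-3-yl]-2-oxoethyl}-4-fluoro-5-methoxybenzoate, 2 3,5-dimethoxy-4-(triisopropylsilyloxy)benzaldehyde
Product: 12 methyl 3-[(2S,3S)-1-[(4S)-4-benzyl-2-oxo-1,3-oxazolidin-3-yl]-3-[3,5-dimethoxy-4-(triisopropylsilyloxy)phenyl]-3-hydroxy-1-oxopropan-2-yl]-4-fluoro-5-methoxybenzoate, via Z-dibutylboron enolate 11 (not isolated)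
Conditions: Bu2BOTf, iPr2NEt, CH2Cl2, −78 to 0 °C; then 2, −78 to 0 °C; pH 7 buffer, MeOH, 30% H2O2, 0 °C
Reagents that add atoms: none
Why: Evans syn aldol: soft enolisation gives Z-boron enolate 11, which reacts through a closed Zimmerman–Traxler chair with the auxiliary carbonyl turned away from the enolate oxygen and the benzyl group blocking one face. The aldehyde is therefore taken up on the other face and both new centres are set together as (2S,3S), syn. The aryl group on the enolate only makes enolisation easier, and aromatic aldehydes are standard partners.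

Step 7
Reactants: 12 methyl 3-[(2S,3S)-1-[(4S)-4-benzyl-2-oxo-1,3-oxazolidin-3-yl]-3-[3,5-dimethoxy-4-(triisopropylsilyloxy)phenyl]-3-hydroxy-1-oxopropan-2-yl]-4-fluoro-5-methoxybenzoate
Product: 13 methyl 3-[(1S,2R)-1-[3,5-dimethoxy-4-(triisopropylsilyloxy)phenyl]-1,3-dihydroxypropan-2-yl]-4-fluoro-5-methoxybenzoate
Conditions: NaBH4, THF/H2O (4:1), 0 °C to rt
Reagents that add atoms: none
Why: Reductive cleavage of an N-acyloxazolidinone by borohydride in wet THF: hydride adds to the exocyclic imide carbonyl, the auxiliary leaves and the aldehyde is reduced further, while the less electrophilic methyl benzoate should be left alone at this temperature. No bond to either stereocentre is broken.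

Step 8
Reactants: 13 methyl 3-[(1S,2R)-1-[3,5-dimethoxy-4-(triisopropylsilyloxy)phenyl]-1,3-dihydroxypropan-2-yl]-4-fluoro-5-methoxybenzoate
Product: 14 methyl 3-[(1S,2R)-1-[3,5-dimethoxy-4-(triisopropylsilyloxy)phenyl]-1-hydroxy-3-(trityloxy)propan-2-yl]-4-fluoro-5-methoxybenzoate
Conditions: Ph3CCl, Et3N, DMAP (cat.), CH2Cl2, rt
Reagents that add atoms: trityl chloride, ClC(c1ccccc1)(c1ccccc1)c1ccccc1
Why: Tritylation through the trityl cation is strongly selective for the primary hydroxyl on steric grounds; the hindered secondary benzylic hydroxyl should stay free, and the amine base keeps the medium from ionising it.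

Step 9
Reactants: 14 methyl 3-[(1S,2R)-1-[3,5-dimethoxy-4-(triisopropylsilyloxy)phenyl]-1-hydroxy-3-(trityloxy)propan-2-yl]-4-fluoro-5-methoxybenzoate
Product: 15 methyl (2S,3R)-2-[3,5-dimethoxy-4-(triisopropylsilyloxy)phenyl]-7-methoxy-3-(trityloxymethyl)-2,3-dihydro-1-benzofuran-5-carboxylate
Conditions: KN(SiMe3)2 (1.2 equiv), THF (0.02 M), −40 °C to rt
Reagents that add atoms: none
Why: The amide base removes the only acidic proton, that of the C2 hydroxyl; the potassium alkoxide adds to C7a to give a Meisenheimer anion whose charge is taken up by the para ester carbonyl, and loss of fluoride restores the arene with the O1–C7a bond in place. The closest known reaction type is the intramolecular nucleophilic aromatic substitution of 2-(2-fluoroaryl)ethanols activated by a para carbonyl group, which gives 2,3-dihydrobenzofurans. The dihydrofuran ring closes in the 5-exo-trig mode, since the π system that accepts the electrons lies outside the new ring. No stereocentre is created: the C2–O bond is never broken and C3 has no acidic hydrogen (the ester is meta to C3a), so the syn pattern of 14 becomes the trans ring of 15 with retention at both centres. The step needs selectivity between the two oxygens, secured by the trityl ether on C9, which cannot migrate to the alkoxide. It also needs selectivity between the aryl carbon and the ester carbonyl, secured by the five-membered transition state and by high dilution, which disfavours intermolecular acyl attack. Regioselectivity on ring A is not at issue because fluorine is the only leaving group and sits ortho to the side chain.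

Step 10
Reactants: 15 methyl (2S,3R)-2-[3,5-dimethoxy-4-(triisopropylsilyloxy)phenyl]-7-methoxy-3-(trityloxymethyl)-2,3-dihydro-1-benzofuran-5-carboxylate
Product: 17 1-[(2S,3R)-2-[3,5-dimethoxy-4-(triisopropylsilyloxy)phenyl]-7-methoxy-3-(trityloxymethyl)-2,3-dihydro-1-benzofuran-5-yl]ethan-1-one, via Weinreb amide 16 (not isolated)
Conditions: MeNHOMe·HCl, iPrMgCl, THF, −20 to 0 °C; then MeMgBr, 0 °C; aq NH4Cl
Reagents that add atoms: methylmagnesium bromide, C[Mg]Br
Why: Ester-to-ketone conversion through a Weinreb amide made in the same flask: the chloromagnesium amide of N,O-dimethylhydroxylamine (formed by iPrMgCl, which is too hindered to attack the aryl ester at this temperature) gives 16. MeMgBr then adds only once because the tetrahedral adduct is held as a five-membered magnesium chelate until work-up. Both hydroxyl groups are capped, so no alkoxide forms next to C2.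

Step 11
Reactants: 17 1-[(2S,3R)-2-[3,5-dimethoxy-4-(triisopropylsilyloxy)phenyl]-7-methoxy-3-(trityloxymethyl)-2,3-dihydro-1-benzofuran-5-yl]ethan-1-one
Product: 18 1-[(2S,3R)-2-[3,5-dimethoxy-4-(triisopropylsilyloxy)phenyl]-3-(hydroxymethyl)-7-methoxy-2,3-dihydro-1-benzofuran-5-yl]ethan-1-one
Conditions: camphorsulfonic acid (cat.), MeOH/CH2Cl2 (1:2), 0 °C to rt
Reagents that add atoms: none
Why: Acid-catalysed methanolysis of a trityl ether through the trityl cation, which forms far more readily than any cation at C2. The aryl silyl ether tolerates mild acid, and keeping the phenol silylated at this stage closes off the quinone methide pathway for the C2–O1 bond.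

Step 12
Reactants: 18 1-[(2S,3R)-2-[3,5-dimethoxy-4-(triisopropylsilyloxy)phenyl]-3-(hydroxymethyl)-7-methoxy-2,3-dihydro-1-benzofuran-5-yl]ethan-1-one
Product: 19 1-[(2S,3R)-2-(4-hydroxy-3,5-dimethoxyphenyl)-3-(hydroxymethyl)-7-methoxy-2,3-dihydro-1-benzofuran-5-yl]ethan-1-one
Conditions: Bu4NF, AcOH, THF, 0 °C
Reagents that add atoms: none
Why: Fluoride-induced cleavage of an aryl silyl ether, driven by the Si–F bond. Acetic acid protonates the phenoxide at once, so it can neither expel the para-acyl aryloxide through a quinone methide nor enolise the ketone.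

## Compound list

1 | syringaldehyde (4-hydroxy-3,5-dimethoxybenzaldehyde) | COc1cc(C=O)cc(OC)c1O | starting material
2 | 3,5-dimethoxy-4-(triisopropylsilyloxy)benzaldehyde | COc1cc(C=O)cc(OC)c1O[Si](C(C)C)(C(C)C)C(C)C | intermediate
3 | methyl 4-fluoro-3-methoxybenzoate | COC(=O)c1ccc(F)c(OC)c1 | starting material
4 | methyl 4-fluoro-3-methoxy-5-(4,4,5,5-tetramethyl-1,3,2-dioxaborolan-2-yl)benzoate | COC(=O)c1cc(OC)c(F)c(B2OC(C)(C)C(C)(C)O2)c1 | intermediate
5 | tert-butyl bromoacetate | CC(C)(C)OC(=O)CBr | starting material
6 | methyl 3-(2-tert-butoxy-2-oxoethyl)-4-fluoro-5-methoxybenzoate | COC(=O)c1cc(OC)c(F)c(CC(=O)OC(C)(C)C)c1 | intermediate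
7 | 2-[2-fluoro-3-methoxy-5-(methoxycarbonyl)phenyl]acetic acid | COC(=O)c1cc(OC)c(F)c(CC(=O)O)c1 | intermediate
8 | (S)-4-benzyl-2-oxazolidinone | O=C1OC[C@H](Cc2ccccc2)N1 | starting material
9 | 2-[2-fluoro-3-methoxy-5-(methoxycarbonyl)phenyl]acetic pivalic anhydride | COC(=O)c1cc(OC)c(F)c(CC(=O)OC(=O)C(C)(C)C)c1 | intermediate (not isolated)
10 | methyl 3-{2-[(4S)-4-benzyl-2-oxo-1,3-oxazolidin-3-yl]-2-oxoethyl}-4-fluoro-5-methoxybenzoate | COC(=O)c1cc(OC)c(F)c(CC(=O)N2[C@@H](Cc3ccccc3)COC2=O)c1 | intermediate
11 | Z-dibutylboron enolate of 10 | CCCCB(CCCC)O/C(=C\c1cc(C(=O)OC)cc(OC)c1F)N1[C@@H](Cc2ccccc2)COC1=O | intermediate (not isolated)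
12 | methyl 3-[(2S,3S)-1-[(4S)-4-benzyl-2-oxo-1,3-oxazolidin-3-yl]-3-[3,5-dimethoxy-4-(triisopropylsilyloxy)phenyl]-3-hydroxy-1-oxopropan-2-yl]-4-fluoro-5-methoxybenzoate | COC(=O)c1cc(OC)c(F)c([C@H](C(=O)N2[C@@H](Cc3ccccc3)COC2=O)[C@H](O)c2cc(OC)c(O[Si](C(C)C)(C(C)C)C(C)C)c(OC)c2)c1 | intermediate
13 | methyl 3-[(1S,2R)-1-[3,5-dimethoxy-4-(triisopropylsilyloxy)phenyl]-1,3-dihydroxypropan-2-yl]-4-fluoro-5-methoxybenzoate | COC(=O)c1cc(OC)c(F)c([C@H](CO)[C@H](O)c2cc(OC)c(O[Si](C(C)C)(C(C)C)C(C)C)c(OC)c2)c1 | intermediate
14 | methyl 3-[(1S,2R)-1-[3,5-dimethoxy-4-(triisopropylsilyloxy)phenyl]-1-hydroxy-3-(trityloxy)propan-2-yl]-4-fluoro-5-methoxybenzoate | COc1cc([C@@H](O)[C@@H](COC(c2ccccc2)(c2ccccc2)c2ccccc2)c2cc(C(=O)OC)cc(OC)c2F)cc(OC)c1O[Si](C(C)C)(C(C)C)C(C)C | intermediate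
15 | methyl (2S,3R)-2-[3,5-dimethoxy-4-(triisopropylsilyloxy)phenyl]-7-methoxy-3-(trityloxymethyl)-2,3-dihydro-1-benzofuran-5-carboxylate | COc1cc([C@H]2Oc3c(OC)cc(C(=O)OC)cc3[C@@H]2COC(c4ccccc4)(c4ccccc4)c4ccccc4)cc(OC)c1O[Si](C(C)C)(C(C)C)C(C)C | intermediate
16 | (2S,3R)-2-[3,5-dimethoxy-4-(triisopropylsilyloxy)phenyl]-N,7-dimethoxy-N-methyl-3-(trityloxymethyl)-2,3-dihydro-1-benzofuran-5-carboxamide | COc1cc([C@H]2Oc3c(OC)cc(C(=O)N(C)OC)cc3[C@@H]2COC(c4ccccc4)(c4ccccc4)c4ccccc4)cc(OC)c1O[Si](C(C)C)(C(C)C)C(C)C | intermediate (not isolated)
17 | 1-[(2S,3R)-2-[3,5-dimethoxy-4-(triisopropylsilyloxy)phenyl]-7-methoxy-3-(trityloxymethyl)-2,3-dihydro-1-benzofuran-5-yl]ethan-1-one | COc1cc([C@H]2Oc3c(OC)cc(C(C)=O)cc3[C@@H]2COC(c4ccccc4)(c4ccccc4)c4ccccc4)cc(OC)c1O[Si](C(C)C)(C(C)C)C(C)C | intermediate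
18 | 1-[(2S,3R)-2-[3,5-dimethoxy-4-(triisopropylsilyloxy)phenyl]-3-(hydroxymethyl)-7-methoxy-2,3-dihydro-1-benzofuran-5-yl]ethan-1-one | COc1cc([C@H]2Oc3c(OC)cc(C(C)=O)cc3[C@@H]2CO)cc(OC)c1O[Si](C(C)C)(C(C)C)C(C)C | intermediate
19 | 1-[(2S,3R)-2-(4-hydroxy-3,5-dimethoxyphenyl)-3-(hydroxymethyl)-7-methoxy-2,3-dihydro-1-benzofuran-5-yl]ethan-1-one | COc1cc([C@H]2Oc3c(OC)cc(C(C)=O)cc3[C@@H]2CO)cc(OC)c1O | target

## Step count and least certain steps

Total step count: 12. Longest linear sequence: 11 steps (3 to 19, steps 2 to 12); the aldehyde branch (1 to 2) joins at step 6.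

**Step 9 (key step).** The most likely failure is slow fluoride displacement, because ring A is activated by a single para ester and carries a donating methoxy group next to the fluorine. Intermolecular attack of the alkoxide on the methyl ester, or silyl transfer from the phenol oxygen, could then compete. The fallback changes the activating group and the way the acetyl group is built. It sets out from 14 and returns at 17.
- The ester of 14 would be reduced with iBu2AlH (CH2Cl2, −78 °C) to the ring-A benzylic alcohol F1.
- Its primary benzylic hydroxyl would be oxidised selectively with TEMPO/PhI(OAc)2 to the fluoro aldehyde F2, the hindered secondary carbinol being left untouched.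
- The para formyl group activates C7a far more strongly and cannot be acylated, so Cs2CO3 in DMF with gentle warming should close the ring to the cyclised aldehyde F3.
- MeMgBr would then give the methyl carbinol F4 as a mixture of carbinol epimers, and Dess–Martin periodinane would oxidise it to 17.

**Step 6.** The likely failures are incomplete conversion and reversal of the aldol during work-up, because the aldehyde is electron-rich and hindered and the aryl-stabilised enolate is a good leaving group for retro-aldol cleavage. Both would lower the diastereomeric purity. The fallback uses the chlorotitanium enolate of an N-acyl thiazolidinethione. It sets out from 7 and 2 and returns at 13.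
- Acid 7 would be coupled (EDC·HCl, DMAP) with the auxiliary (S)-4-benzyl-1,3-thiazolidine-2-thione F5 to give the N-acyl thiazolidinethione F6.
- F6 would be enolised with TiCl4, iPr2NEt and N-methyl-2-pyrrolidinone (one equivalent each, the non-chelated regime that gives the same syn isomer as the boron aldol) and combined with 2 to give the titanium aldol adduct F7.
- The thiazolidinethione is cleaved by NaBH4 under milder conditions than the oxazolidinone, giving 13 directly.

**Step 7.** The likely failures are retro-aldol cleavage of the β-alkoxide under the basic borohydride conditions and partial hydride attack on the ring-A methyl ester. The fallback separates cleavage from reduction. It sets out from 12 and returns at 13.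
- LiOH/H2O2 (THF/H2O, 0 °C) would remove the auxiliary by attack at the exocyclic carbonyl and give the β-hydroxy acid F8.
- BH3·SMe2 would then reduce the carboxylic acid selectively in the presence of the methyl ester to give 13.

**Step 3.** The likely failure is protodeboronation of the ortho-fluoro arylboronate under aqueous base, or consumption of the bromoacetate by the base, before transmetalation. The fallback reverses the polarity of the coupling. It sets out from 4 and returns at 6.
- CuBr2 in aqueous MeOH would convert 4 into the aryl bromide F9.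
- F9 would be coupled under Pd2(dba)3/XPhos in THF with the zinc enolate bromo(2-tert-butoxy-2-oxoethyl)zinc F10, made from 5 and Zn. This is a Reformatsky–Negishi arylation that tolerates the methyl ester and gives 6.

**Step 10.** The likely failure is over-addition at the ester carbon if amide formation is incomplete when MeMgBr is introduced, leading to a tertiary carbinol. The fallback avoids a carbon nucleophile at the acyl carbon. It sets out from 15 and returns at 17.
- Methylenation of the ester with Cp2Ti(μ-Cl)(μ-CH2)AlMe2 (Tebbe methylenation, THF/pyridine, −40 °C to rt) would give the methyl enol ether F11.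
- Brief treatment with oxalic acid in wet THF would hydrolyse F11 to 17.

## Further compounds

F1 | step 9 | [3-[(1S,2R)-1-[3,5-dimethoxy-4-(triisopropylsilyloxy)phenyl]-1-hydroxy-3-(trityloxy)propan-2-yl]-4-fluoro-5-methoxyphenyl]methanol | COc1cc([C@@H](O)[C@@H](COC(c2ccccc2)(c2ccccc2)c2ccccc2)c2cc(CO)cc(OC)c2F)cc(OC)c1O[Si](C(C)C)(C(C)C)C(C)C
F2 | step 9 | 3-[(1S,2R)-1-[3,5-dimethoxy-4-(triisopropylsilyloxy)phenyl]-1-hydroxy-3-(trityloxy)propan-2-yl]-4-fluoro-5-methoxybenzaldehyde | COc1cc([C@@H](O)[C@@H](COC(c2ccccc2)(c2ccccc2)c2ccccc2)c2cc(C=O)cc(OC)c2F)cc(OC)c1O[Si](C(C)C)(C(C)C)C(C)C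
F3 | step 9 | (2S,3R)-2-[3,5-dimethoxy-4-(triisopropylsilyloxy)phenyl]-7-methoxy-3-(trityloxymethyl)-2,3-dihydro-1-benzofuran-5-carbaldehyde | COc1cc([C@H]2Oc3c(OC)cc(C=O)cc3[C@@H]2COC(c4ccccc4)(c4ccccc4)c4ccccc4)cc(OC)c1O[Si](C(C)C)(C(C)C)C(C)C
F4 | step 9 | 1-[(2S,3R)-2-[3,5-dimethoxy-4-(triisopropylsilyloxy)phenyl]-7-methoxy-3-(trityloxymethyl)-2,3-dihydro-1-benzofuran-5-yl]ethan-1-ol (both carbinol epimers) | COc1cc([C@H]2Oc3c(OC)cc(C(C)O)cc3[C@@H]2COC(c4ccccc4)(c4ccccc4)c4ccccc4)cc(OC)c1O[Si](C(C)C)(C(C)C)C(C)C
F5 | step 6 | (S)-4-benzyl-1,3-thiazolidine-2-thione | S=C1SC[C@H](Cc2ccccc2)N1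
F6 | step 6 | methyl 3-{2-[(4S)-4-benzyl-2-thioxo-1,3-thiazolidin-3-yl]-2-oxoethyl}-4-fluoro-5-methoxybenzoate | COC(=O)c1cc(OC)c(F)c(CC(=O)N2[C@@H](Cc3ccccc3)CSC2=S)c1
F7 | step 6 | methyl 3-[(2S,3S)-1-[(4S)-4-benzyl-2-thioxo-1,3-thiazolidin-3-yl]-3-[3,5-dimethoxy-4-(triisopropylsilyloxy)phenyl]-3-hydroxy-1-oxopropan-2-yl]-4-fluoro-5-methoxybenzoate | COC(=O)c1cc(OC)c(F)c([C@H](C(=O)N2[C@@H](Cc3ccccc3)CSC2=S)[C@H](O)c2cc(OC)c(O[Si](C(C)C)(C(C)C)C(C)C)c(OC)c2)c1
F8 | step 7 | (2S,3S)-3-[3,5-dimethoxy-4-(triisopropylsilyloxy)phenyl]-2-[2-fluoro-3-methoxy-5-(methoxycarbonyl)phenyl]-3-hydroxypropanoic acid | COC(=O)c1cc(OC)c(F)c([C@H](C(=O)O)[C@H](O)c2cc(OC)c(O[Si](C(C)C)(C(C)C)C(C)C)c(OC)c2)c1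
F9 | step 3 | methyl 3-bromo-4-fluoro-5-methoxybenzoate | COC(=O)c1cc(OC)c(F)c(Br)c1
F10 | step 3 | bromo(2-tert-butoxy-2-oxoethyl)zinc | CC(C)(C)OC(=O)C[Zn]Br
F11 | step 10 | triisopropyl{4-[(2S,3R)-7-methoxy-5-(1-methoxyethenyl)-3-(trityloxymethyl)-2,3-dihydro-1-benzofuran-2-yl]-2,6-dimethoxyphenoxy}silane | COc1cc([C@H]2Oc3c(OC)cc(C(=C)OC)cc3[C@@H]2COC(c4ccccc4)(c4ccccc4)c4ccccc4)cc(OC)c1O[Si](C(C)C)(C(C)C)C(C)C
A1 | alternative 1 | tert-butyl{[(2R,3S)-3-[3,5-dimethoxy-4-(methoxymethoxy)phenyl]-2-[3-methoxy-2-(methoxymethoxy)-5-(2-methyl-1,3-dioxolan-2-yl)phenyl]-3-(4,4,5,5-tetramethyl-1,3,2-dioxaborolan-2-yl)propyl]oxy}dimethylsilane | COCOc1c(OC)cc(cc1OC)[C@@H](B2OC(C)(C)C(C)(C)O2)[C@@H](CO[Si](C)(C)C(C)(C)C)c3cc(C4(C)OCCO4)cc(OC)c3OCOC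
A2 | alternative 1 | 2-[3-bromo-5-methoxy-4-(methoxymethoxy)phenyl]-2-methyl-1,3-dioxolane | COCOc1c(Br)cc(C2(C)OCCO2)cc1OC
A3 | alternative 1 | (E)-tert-butyldimethyl{[3-(4,4,5,5-tetramethyl-1,3,2-dioxaborolan-2-yl)prop-2-en-1-yl]oxy}silane | CC(C)(C)[Si](C)(C)OC/C=C/B1OC(C)(C)C(C)(C)O1
A4 | alternative 1 | 5-bromo-1,3-dimethoxy-2-(methoxymethoxy)benzene | COCOc1c(OC)cc(Br)cc1OC
A5 | alternative 2 | methyl (2S,3S)-2-[3,5-dimethoxy-4-(methoxymethoxy)phenyl]-7-methoxy-5-(2-methyl-1,3-dioxolan-2-yl)-2,3-dihydro-1-benzofuran-3-carboxylate | COc1cc([C@H]2Oc3c(OC)cc(C4(C)OCCO4)cc3[C@@H]2C(=O)OC)cc(OC)c1OCOC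
A6 | alternative 2 | methyl 2-diazo-2-[2-{[3,5-dimethoxy-4-(methoxymethoxy)phenyl]methoxy}-3-methoxy-5-(2-methyl-1,3-dioxolan-2-yl)phenyl]acetate | COC(=O)C(=[N+]=[N-])c1cc(C2(C)OCCO2)cc(OC)c1OCc1cc(OC)c(OCOC)c(OC)c1
A7 | alternative 3 | 2-[(2S,3S)-3-allyl-2-[3,5-dimethoxy-4-(methoxymethoxy)phenyl]-7-methoxy-2-(4,4,5,5-tetramethyl-1,3,2-dioxaborolan-2-yl)-2,3-dihydro-1-benzofuran-5-yl]-2-methyl-1,3-dioxolane | COCOc1c(OC)cc(cc1OC)[C@@]2(B3OC(C)(C)C(C)(C)O3)Oc4c(OC)cc(C5(C)OCCO5)cc4[C@@H]2CC=C
A8 | alternative 3 | 2-(7-methoxy-1-benzofuran-5-yl)-2-methyl-1,3-dioxolane | COc1cc(C2(C)OCCO2)cc2ccoc12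
A9 | alternative 3 | 2-[3,5-dimethoxy-4-(methoxymethoxy)phenyl]-4,4,5,5-tetramethyl-1,3,2-dioxaborolane | COCOc1c(OC)cc(B2OC(C)(C)C(C)(C)O2)cc1OC
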